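## The problem

Pentabromopseudilin (14) is a biaryl. A phenol (ring A: C1 OH, C2 Br, C4 Br) is joined through C6 to C2' of a pyrrole (ring B), and the three remaining pyrrole carbons C3', C4' and C5' all carry bromine. The rings share only the C6–C2' bond, so the skeleton is small; the task is to place five bromines and one oxygen regiospecifically on two electron-rich rings. There is no stereocentre and the biaryl axis is not configurationally stable, so nothing has to be controlled in space. The only stereo elements on the way are the two bridgeheads of the transient lactone 10, which vanish on aromatisation. The free tribromopyrrole is the fragile part (acid, oxidants, light) and should appear last. The C–Br bonds do not tolerate organolithium reagents or zerovalent palladium, so every metal-mediated C–C bond should be made before bromine is on the molecule. Electrophilic bromination of ring A would need the free phenol and would compete with the far more nucleophilic pyrrole, so it is better to bring the ring A bromines in with a building block. The feature that allows this is that C2(Br)–C3(H)–C4(Br)–C5(H) of ring A is the diene C3–C6 of 3,5-dibromo-2-pyrone (2), while the pair C1(O)–C6(C2') is an alkyne with oxygen on one carbon and the pyrrole on the other, the ynol ether 9.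

## Retrosynthesis

**C3'–Br, C4'–Br, C5'–Br (14 ⇒ 13).** The three ring B bromines are cut first. Their formation needs no regiocontrol: every free pyrrole carbon of 13 is to be brominated, and ring A of 13 has no open ortho or para position and is deactivated by two bromines. The alternative of cutting all five C–Br bonds here would tie the halogenation of both rings to one event. The precursor 13 is a simple hydroxyphenylpyrrole; the forward step only has to stop at three equivalents of electrophile.

**N–S and O–CH3 (13 ⇒ 12 ⇒ 11).** Both protecting groups are removed before the bromination so that the last step forms the target directly. The ether is cleaved first, by a Lewis acid, while the sulfonyl group still shields the pyrrole from acid. The N–S bond is then cleaved by base, which the phenoxide tolerates. The reverse order would expose a free pyrrole to the Lewis acid. Compound 11 is a robust, fully protected biaryl.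

**C1–C2 and C5–C6 of ring A (11 ⇒ 2 + 9, through 10).** This is the central cut. The neighbouring option, making C6–C2' by cross-coupling, would need a benzene with three different halogens and would bring zerovalent palladium next to two aryl bromides. Brominating a preformed anisole is not viable, because the ether does not activate ring A enough for selective bromination. The cycloaddition cut instead delivers both bromines, the oxygen and the pyrrole in one event from two small achiral pieces. The forward reaction must be a regioselective [4+2] addition across pyrone C3 and C6, followed by decarboxylative cycloreversion of the bridged lactone 10.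

**C2'–C(sp) (9 ⇒ 5 + 6, through 7 and 8).** The ynol ether is cut at the pyrrole–alkyne bond. Forming the O–C(sp) bond instead has no general method, and a Sonogashira coupling would require isolating the volatile free alkoxyacetylene. The acetylide 7 is therefore made in the flask from the chloroacetal 6, moved to zinc (8) and coupled with the iodide 5. The forward reaction must be a mild sp–sp2 coupling that leaves the acid-sensitive ynol ether untouched.

**C2'–I (5 ⇒ 3, through 4).** The iodide comes from the sulfonylpyrrole 3 by directed lithiation at the carbon next to nitrogen (4) and iodination. Electrophilic iodination of 3 would give isomer mixtures; the sulfonyl group fixes the site of metalation.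

**C3–Br and C5–Br of the pyrone (2 ⇒ 1).** The dibromopyrone is reached in one step from coumalic acid 1. One bromine replaces the carboxyl group and the other enters at C3, so the 3,5-pattern follows from the structure of 1.

## Roads not taken

**Alternative 1:** Ring B is cut at N1'–C5' and C3'–C4'. C2' and C3' come from an aryl methyl ketoxime, C4' and C5' from acetylene A2.
- Forward key step: (E)-2'-methoxyacetophenone oxime A1 is heated with acetylene A2 in KOH/DMSO (Trofimov reaction). O-Vinylation, tautomerisation, a [3,3] shift and cyclodehydration give 2-(2-methoxyphenyl)-1H-pyrrole A3.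
- Completion: ether cleavage to 2-(1H-pyrrol-2-yl)phenol A4, then fivefold bromination to 14.
- Merits: about four steps from a cheap ketone, clearly shorter than the seven proposed here. The perbromination is self-directing, since the five positions to be brominated are exactly the activated ones.
- Weak points: acetylene A2 under superbasic conditions at elevated temperature is a safety and equipment burden. N-Vinylation of A3 by excess A2 is an inherent side reaction. All five bromines enter in one undifferentiated event that passes through under-brominated mixtures.
- Comparison: for 14 alone this road is shorter. The chosen plan offers instead a ring A halogen pattern fixed by construction and independent of ring B, no acetylene chemistry, and a final bromination confined to one ring.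

**Alternative 2:** Ring B is cut at C2'–C3', N1'–C2' and C4'–Br.
- Forward key step: 3,5-dibromo-2-methoxybenzoyl chloride A5 is coupled with tert-butyl prop-2-ynylcarbamate A6 (PdCl2(PPh3)2, CuI, triethylamine) to the ynone A7. Bromide (LiBr, toluenesulfonic acid) adds to its β-carbon and the carbamate nitrogen condenses with the ketone, giving tert-butyl 4-bromo-2-(3,5-dibromo-2-methoxyphenyl)-1H-pyrrole-1-carboxylate A8.
- Completion: carbamate removal, two further brominations, ether cleavage.
- Merits: a one-pot three-component ring synthesis that carries the ring A bromines in from A5 and installs C4'–Br. The length is similar to or one step shorter than the chosen plan, and the ring-forming sequence is an established reaction type.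
- Weak points: the halide addition–cyclocondensation is best established with iodide, and bromide is the weaker nucleophile. The acid needed for it threatens the carbamate before cyclisation. The palladium step runs in the presence of two aryl bromides; it should be chemoselective, since the acyl chloride reacts first, but this is not guaranteed. The early C4' bromine saves nothing, since two more brominations follow anyway.
- Comparison: the chosen plan has the less tested key step. It offers instead palladium chemistry finished before any aryl bromide exists, and a ring B that stays unsubstituted and sulfonyl-protected until the last step.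

**Alternative 3:** Ring B is cut at C2'–C3' and C4'–C5' (van Leusen-type [3+2]).
- Forward key step: the anion (NaH, THF) of racemic (3,5-dibromo-2-methoxyphenyl)(tosyl)methyl isocyanide A9 adds to tert-butyl acrylate A10. The ester enolate closes onto the isocyanide carbon and sulfinate is lost, giving tert-butyl 5-(3,5-dibromo-2-methoxyphenyl)-1H-pyrrole-3-carboxylate A11.
- Merits: a dependable pyrrole synthesis, with ring A fully halogenated from the start.
- Weak points: A9 is a hindered ortho-substituted isocyanide that needs two steps of its own. The ester carbon at C4' is not part of 14 and must be removed by ester cleavage and (bromo)decarboxylation. The total is about seven steps, no shorter than the chosen plan.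
- Comparison: the ring-forming step is better precedented than the chosen key step. The chosen plan offers instead no sacrificial carbon, two commercial starting blocks for the key step partners, and a more convergent assembly.

Key step: step 4

## Route

Remark on the chemistry: lactone 10 is chiral but forms as a racemate and does not persist; its SMILES shows one enantiomer. Compounds 1, 3 and 6 are taken as purchased.

Step 1
Reactants: 1 coumalic acid (2-oxo-2H-pyran-5-carboxylic acid)
Product: 2 3,5-dibromo-2H-pyran-2-one
Conditions: NBS (2.5 equiv), LiOAc, MeCN–H2O, rt
Reagents that add atoms: N-bromosuccinimide, O=C1CCC(=O)N1Br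
Why: Brominative decarboxylation: electrophilic bromine attacks C5 of the carboxylate ipso with loss of CO2, and a second equivalent substitutes C3, the other nucleophilic pyrone carbon; this is the established one-pot access to 2.

Step 2
Reactants: 3 1-tosyl-1H-pyrrole
Product: 5 2-iodo-1-tosyl-1H-pyrrole, via 2-lithio-1-tosylpyrrole 4 (not isolated)
Conditions: LiN(i-Pr)2, THF, −78 °C; I2, THF, −78 °C → rt; aq Na2S2O3
Reagents that add atoms: iodine, II
Why: Directed lithiation of an N-sulfonylpyrrole at C2 (acidified and coordinated by the sulfonyl group) followed by iodinolysis of the C–Li bond; the amide base at −78 °C avoids attack at sulfur and sulfonyl migration.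

Step 3
Reactants: 6 chloroacetaldehyde dimethyl acetal (2-chloro-1,1-dimethoxyethane); 5 2-iodo-1-tosyl-1H-pyrrole
Product: 9 2-(methoxyethynyl)-1-tosyl-1H-pyrrole, via lithium methoxyacetylide 7 (not isolated), via methoxyethynylzinc chloride 8 (not isolated)
Conditions: Et2NH, n-BuLi, THF, −78 → 0 °C; 6 (1.5 equiv), 0 °C; ZnCl2 (THF), 0 °C; 5, Pd(PPh3)4 (5 mol %), rt; aq NaHCO3
Reagents that add atoms: none
Why: Three equivalents of LiNEt2 eliminate methanol and HCl from 6 and deprotonate the resulting methoxyacetylene; transmetalation to zinc and Negishi coupling with the heteroaryl iodide under zerovalent palladium is a known way to aryl ynol ethers. Excess ZnCl2 also binds the methoxide formed, which protects the N-sulfonyl group.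

Step 4
Reactants: 2 3,5-dibromo-2H-pyran-2-one; 9 2-(methoxyethynyl)-1-tosyl-1H-pyrrole
Product: 11 2-(3,5-dibromo-2-methoxyphenyl)-1-tosyl-1H-pyrrole, via bridged lactone 10 (not isolated)
Conditions: 2 (1.2 equiv), PhMe (degassed), 110 °C, Ar
Reagents that add atoms: none
Why: Inverse-electron-demand Diels–Alder reaction followed by retro-Diels–Alder loss of CO2, the known route from 2-pyrones and alkynes to benzenes; the closest cases are cycloadditions of 2 with enol ethers and of 2-pyrones with donor alkynes such as ynamines. The electron-poor diene C3=C4–C5=C6 of 2 reacts with the electron-rich triple bond of 9 in an asynchronous [4+2] addition. The leading bond joins the alkyne carbon β to oxygen (the pyrrolyl-bearing, nucleophilic one) to pyrone C6, the vinylogous acceptor position, and the methoxy-bearing carbon closes onto C3. Ring A is thus closed by intermolecular [4+2] cycloaddition (C5–C6 and C1–C2 in target numbering) to the bridged dienyl lactone 10, which should not survive at 110 °C and aromatises by cycloreversion. No stereocentre remains, because the two bridgeheads of racemic 10 become sp2 carbons of ring A. The selectivity needed is regiochemical and rests on the matched polarisation of the partners; the electron-withdrawing N-sulfonyl group keeps methoxy the dominant donor on the alkyne and keeps the pyrrole from acting as a diene or nucleophile. The methyl ether has no β-hydrogen, so the retro-ene fragmentation to a ketene that limits higher alkyl ynol ethers on heating is excluded.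

Step 5
Reactants: 11 2-(3,5-dibromo-2-methoxyphenyl)-1-tosyl-1H-pyrrole
Product: 12 2,4-dibromo-6-(1-tosyl-1H-pyrrol-2-yl)phenol
Conditions: BBr3 (2.5 equiv), CH2Cl2, −78 °C → rt; H2O
Reagents that add atoms: none
Why: Lewis-acid cleavage of an aryl methyl ether (boron binds the twisted, hindered methoxy oxygen and bromide attacks the methyl group by SN2). The sulfonamide and the aryl bromides are inert, and the sulfonyl group keeps the pyrrole unreactive toward acid.

Step 6
Reactants: 12 2,4-dibromo-6-(1-tosyl-1H-pyrrol-2-yl)phenol
Product: 13 2,4-dibromo-6-(1H-pyrrol-2-yl)phenol
Conditions: NaOH (aq, excess), 1,4-dioxane, 80 °C, Ar; aq NH4Cl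
Reagents that add atoms: none
Why: Hydrolytic N-desulfonylation: hydroxide attacks sulfur and the pyrrolide leaves, a standard deprotection of N-sulfonylpyrroles. The alcohol-free medium excludes alkyl sulfonate formation and therefore O- or N-alkylation. Any sulfonyl transfer to the neighbouring phenoxide would give an aryl sulfonate that the same conditions hydrolyse to 13.

Step 7
Reactants: 13 2,4-dibromo-6-(1H-pyrrol-2-yl)phenol
Product: 14 pentabromopseudilin, 2,4-dibromo-6-(3,4,5-tribromo-1H-pyrrol-2-yl)phenol
Conditions: NBS (3.0 equiv), THF, −78 → 0 °C, dark; aq Na2S2O3
Reagents that add atoms: N-bromosuccinimide, O=C1CCC(=O)N1Br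
Why: Threefold electrophilic aromatic bromination of the pyrrole (C5' first, then C3' and C4'). Ring A has no free ortho or para position and carries two deactivating bromines, so the reagent is consumed by ring B; exhaustive bromination of hydroxyphenylpyrroles to this substitution pattern is a known reaction type.

## Compound list

1 | coumalic acid (2-oxo-2H-pyran-5-carboxylic acid) | OC(=O)c1ccc(=O)oc1 | starting material
2 | 3,5-dibromo-2H-pyran-2-one | O=c1occ(Br)cc1Br | intermediate
3 | 1-tosyl-1H-pyrrole | Cc1ccc(cc1)S(=O)(=O)n1cccc1 | starting material
4 | 2-lithio-1-tosyl-1H-pyrrole | [Li]c1cccn1S(=O)(=O)c1ccc(C)cc1 | intermediate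
5 | 2-iodo-1-tosyl-1H-pyrrole | Ic1cccn1S(=O)(=O)c1ccc(C)cc1 | intermediate
6 | chloroacetaldehyde dimethyl acetal (2-chloro-1,1-dimethoxyethane) | COC(CCl)OC | starting material
7 | lithium methoxyacetylide | [Li]C#COC | intermediate
8 | methoxyethynylzinc chloride | Cl[Zn]C#COC | intermediate
9 | 2-(methoxyethynyl)-1-tosyl-1H-pyrrole | COC#Cc1cccn1S(=O)(=O)c1ccc(C)cc1 | intermediate
10 | 4,7-dibromo-5-methoxy-6-(1-tosyl-1H-pyrrol-2-yl)-2-oxabicyclo[2.2.2]octa-5,7-dien-3-one (racemic, bridgehead configuration fixed by the bicycle, one enantiomer drawn) | O=C1O[C@@H]2C(Br)=C[C@@]1(Br)C(OC)=C2c1cccn1S(=O)(=O)c1ccc(C)cc1 | intermediate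
11 | 2-(3,5-dibromo-2-methoxyphenyl)-1-tosyl-1H-pyrrole | COc1c(Br)cc(Br)cc1-c1cccn1S(=O)(=O)c1ccc(C)cc1 | intermediate
12 | 2,4-dibromo-6-(1-tosyl-1H-pyrrol-2-yl)phenol | Oc1c(Br)cc(Br)cc1-c1cccn1S(=O)(=O)c1ccc(C)cc1 | intermediate
13 | 2,4-dibromo-6-(1H-pyrrol-2-yl)phenol | Oc1c(Br)cc(Br)cc1-c1ccc[nH]1 | intermediate
14 | pentabromopseudilin, 2,4-dibromo-6-(3,4,5-tribromo-1H-pyrrol-2-yl)phenol | Oc1c(Br)cc(Br)cc1-c1[nH]c(Br)c(Br)c1Br | target

## Step count and risk

Total: 7 steps. Longest linear sequence: 6 steps (3 → 5 → 9 → 11 → 12 → 13 → 14); the pyrone branch (1 → 2) adds one step and joins at step 4.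

**Step 4 (key step).**
- What may go wrong: the ynol ether may be consumed by thermal oligomerisation or adventitious hydration faster than it adds to the pyrone, since the sulfonylpyrrole lowers its nucleophilicity. Regiocontrol may erode if the pyrrolyl group competes with methoxy as the polarising donor. Addition at pyrone C6 may be stepwise and end in ring opening instead of ring closure.
- Fallback (from 3, back at 11): ring A is bought with its halogens and the biaryl bond is made by cross-coupling. Compound 3 is lithiated as in step 2 (through 4) and quenched with B(Oi-Pr)3 and aqueous acid to give (1-tosyl-1H-pyrrol-2-yl)boronic acid F1. Commercial 2,4-dibromophenol is iodinated at its free ortho position (N-iodosuccinimide, TsOH, MeCN) to 2,4-dibromo-6-iodophenol F2 and O-methylated (MeI, K2CO3, acetone) to 1,5-dibromo-3-iodo-2-methoxybenzene F3. Suzuki–Miyaura coupling of F1 with F3 (Pd(PPh3)4, Na2CO3, DME–H2O, 60 °C) at the C–I bond, which undergoes oxidative addition well before the C–Br bonds, returns 11.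

**Step 3.**
- What may go wrong: the alkoxyethynyl metal species may decompose, or transmetalation may be sluggish in the presence of lithium methoxide and diethylamine, so that coupling loses to homocoupling or to cleavage of the sulfonyl group. The product may hydrate on acidic silica during isolation.
- Fallback (from 3, back at 9, bypassing 5): the triple bond is made by elimination instead of coupling. Friedel–Crafts acylation of 3 with methoxyacetic acid and trifluoroacetic anhydride (CH2Cl2, rt), which is C2-selective for N-sulfonylpyrroles, gives 2-methoxy-1-(1-tosyl-1H-pyrrol-2-yl)ethan-1-one F4. Chelation-controlled enolisation and O-sulfonylation (LiN(SiMe3)2, PhNTf2, THF, −78 °C) give (Z)-2-methoxy-1-(1-tosyl-1H-pyrrol-2-yl)ethenyl trifluoromethanesulfonate F5. Anti-elimination of triflate (KOt-Bu, THF, −78 → 0 °C) returns 9.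

**Step 7.**
- What may go wrong: the third bromination at C3'/C4' is the slowest, and the electron-rich phenol may be oxidised in competition (ipso attack para to the hydroxyl). The result would be under-brominated mixtures or degradation of the free phenol–pyrrole under the oxidant.
- Fallback (from 11, back at 14): the order of the last three operations is changed so that the oxidant never meets a free phenol. N-Desulfonylation of 11 (NaOH, aqueous 1,4-dioxane, 80 °C) gives 2-(3,5-dibromo-2-methoxyphenyl)-1H-pyrrole F6. Tribromination (NBS, 3 equiv, THF, −78 → 0 °C) gives 2,3,4-tribromo-5-(3,5-dibromo-2-methoxyphenyl)-1H-pyrrole F7. Ether cleavage (BBr3, CH2Cl2, −78 °C → rt) returns 14.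

## Further compounds

F1 | step 4 | (1-tosyl-1H-pyrrol-2-yl)boronic acid | OB(O)c1cccn1S(=O)(=O)c1ccc(C)cc1
F2 | step 4 | 2,4-dibromo-6-iodophenol | Oc1c(Br)cc(Br)cc1I
F3 | step 4 | 1,5-dibromo-3-iodo-2-methoxybenzene | COc1c(Br)cc(Br)cc1I
F4 | step 3 | 2-methoxy-1-(1-tosyl-1H-pyrrol-2-yl)ethan-1-one | COCC(=O)c1cccn1S(=O)(=O)c1ccc(C)cc1
F5 | step 3 | (Z)-2-methoxy-1-(1-tosyl-1H-pyrrol-2-yl)ethenyl trifluoromethanesulfonate | CO/C=C(OS(=O)(=O)C(F)(F)F)/c1cccn1S(=O)(=O)c1ccc(C)cc1
F6 | step 7 | 2-(3,5-dibromo-2-methoxyphenyl)-1H-pyrrole | COc1c(Br)cc(Br)cc1-c1ccc[nH]1
F7 | step 7 | 2,3,4-tribromo-5-(3,5-dibromo-2-methoxyphenyl)-1H-pyrrole | COc1c(Br)cc(Br)cc1-c1[nH]c(Br)c(Br)c1Br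
A1 | alternative 1 | (E)-1-(2-methoxyphenyl)ethan-1-one oxime | COc1ccccc1/C(C)=N/O
A2 | alternative 1 | acetylene | C#C
A3 | alternative 1 | 2-(2-methoxyphenyl)-1H-pyrrole | COc1ccccc1-c1ccc[nH]1
A4 | alternative 1 | 2-(1H-pyrrol-2-yl)phenol | Oc1ccccc1-c1ccc[nH]1
A5 | alternative 2 | 3,5-dibromo-2-methoxybenzoyl chloride | COc1c(Br)cc(Br)cc1C(Cl)=O
A6 | alternative 2 | tert-butyl prop-2-ynylcarbamate | C#CCNC(=O)OC(C)(C)C
A7 | alternative 2 | tert-butyl [4-(3,5-dibromo-2-methoxyphenyl)-4-oxobut-2-yn-1-yl]carbamate | COc1c(Br)cc(Br)cc1C(=O)C#CCNC(=O)OC(C)(C)C
A8 | alternative 2 | tert-butyl 4-bromo-2-(3,5-dibromo-2-methoxyphenyl)-1H-pyrrole-1-carboxylate | COc1c(Br)cc(Br)cc1-c1cc(Br)cn1C(=O)OC(C)(C)C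
A9 | alternative 3 | (3,5-dibromo-2-methoxyphenyl)(tosyl)methyl isocyanide (racemic) | COc1c(Br)cc(Br)cc1C([N+]#[C-])S(=O)(=O)c1ccc(C)cc1
A10 | alternative 3 | tert-butyl acrylate | C=CC(=O)OC(C)(C)C
A11 | alternative 3 | tert-butyl 5-(3,5-dibromo-2-methoxyphenyl)-1H-pyrrole-3-carboxylate | COc1c(Br)cc(Br)cc1-c1cc(C(=O)OC(C)(C)C)c[nH]1
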